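A closed, stirred vessel held substrate and reagent at constant temperature. Beta had already run, and I had to say what the new flask held at 4.0 min.

| flask | substrate | reagent | remark | time |
|---|---|---|---|---|
| beta | 0.30 M | 0.12 M | run made earlier |  |
| flask | 0.20 M | 0.120 M |  | 4.0 min |

beta run (percent of the substrate charged)

| time / s | target / % | substrate / % | side product A / % |
|---|---|---|---|
| 10.0 | 2 | 84 | 0 |
| 20.0 | 0 | 75 | 0 |
| 40.0 | 7 | 62 | 0 |
| 80.0 | 7 | 44 | 1 |

(scatter of a reading: 2 percentage points)

1. how much target the flask holds at 4.0 min, in percent of the substrate charged
2. how much substrate the flask holds at 4.0 min, in percent of the substrate charged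
3. how much side product A the flask holds at 4.0 min, in percent of the substrate charged

By 80.0 s beta had lost 0.168 M of substrate, more than its 0.12 M of reagent, so substrate had a way out besides the reagent. In beta, the logarithm of substrate fell at 0.0174 s⁻¹ over the first 10.0 s. I treated this quick opening as over and took the tail constant k_t, the slope of ln(substrate) between beta's last two readings, 0.00857 s⁻¹, as a pseudo-first-order constant for the free substrate; as read from these scattered readings, it was about half the opening slope.

For the flask, my estimate of the lower bound used beta's average slope, 0.0103 s⁻¹, faster than k_t, and gave 8.52 %. My estimate of the upper bound treated the fall as second order in substrate, so that the flask's smaller charge slowed it, and gave 28.2 %. To tighten this, I assumed the flask matched beta's percentage at 80.0 s, ran k_t for the remaining time, and committed to 11.2 %.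

Of its two rate laws the forecast wrote: “Both fit beta”. It put substrate at 21 %, inside my bracket but above my figure, with target at 30 % and side product A at 4 %.

The flask gave substrate 11.6 %, target 26.8 % and side product A 19.0 %.

    intermediate A → side product A (k = 0.00480 s⁻¹)
    substrate + intermediate A → side product B (k = 0.0450 M⁻¹ s⁻¹)
    intermediate B → target (k = 0.0150 s⁻¹)
    substrate → intermediate A (k = 0.00530 s⁻¹)
    substrate + reagent ⇌ intermediate B (K = 4.10 M⁻¹, k = 0.110 M⁻¹ s⁻¹)

Substrate in the flask lay inside the bracket, close to the 11.2 % from k_t and 9.4 percentage points below the forecast, while side product A stood 15 points above the forecast. Changing the substrate charge from beta's to the flask's left the percentage at beta's last reading at 43.6 %, the starting point of the tail. For the neighbouring flask, the same charges read at 2.5 min, k_t from that starting point gave 24.1 %, and that neighbouring flask held 24.3 % of its substrate.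

The readings are simulated with made-up constants; the scatter is artificial.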